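**Retrosynthetic overview**
- The 1,2-dioxane is the last ring. Cutting C6–O and C3–O leads back to a 5-alkenyl tetronic acid plus O2: Markovnikov hydroperoxidation of a C6 methylidene group, then peroxyhemiketal closure on C3.
- The lactone is the second ring. The tetronic acid comes from a 5,5-disubstituted dioxolanone and the enolate of ethyl acetate (Claisen, then lactonisation).
- The C4–C5 bond comes from alkylating the L-lactic acid/pivalaldehyde dioxolanone (first, temporary ring) with a 2-substituted allyl bromide.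
- The allyl bromide comes from an allylsilane, which comes from a β-methyl ester. C8 is set by asymmetric conjugate addition of the side-chain Grignard reagent to methyl crotonate.
- The side chain comes from 5-bromopent-1-yne, Me3Al and benzyl bromide (carboalumination, cross-coupling; E-alkene).

Assumption: locants used below are C1 lactone C=O, C2 CH2, C3 peroxyhemiketal carbon, C4 C(CH3)–O(lactone), C5 CH2, C6 C(CH3)–OO, C7 CH2, C8 CH(CH3), C9–C11 CH2, C12=C13, C14 benzylic CH2. The SMILES reads as 3R,4R,6R,8R,12E with a cis ring fusion.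

**Step 1**
Reactants: 1 5-bromopent-1-yne; 2 benzyl bromide
Product: 4 [(2E)-6-bromo-3-methylhex-2-en-1-yl]benzene, via alkenylalane 3 (not isolated)
Conditions: Me3Al (2 equiv), Cp2ZrCl2 (0.2 equiv), CH2Cl2, 0 °C to rt; then 2, Pd(PPh3)4 (3 mol%), THF, rt
Reagents that add atoms: trimethylaluminium, C[Al](C)C
Why: Negishi zirconium-catalysed carboalumination adds methyl and aluminium syn with the metal on the terminal carbon, and the palladium-catalysed coupling of the alkenylalane with the benzylic bromide retains geometry, so the E-trisubstituted alkene is fixed while the unactivated primary bromide is untouched.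

**Step 2**
Reactants: 4 [(2E)-6-bromo-3-methylhex-2-en-1-yl]benzene; 5 methyl (E)-but-2-enoate
Product: 7 methyl (3R,7E)-3,7-dimethyl-9-phenylnon-7-enoate, via Grignard reagent 6 (not isolated)
Conditions: Mg, I2 (cat.), Et2O, reflux; then add to 5 (1.2 equiv), CuBr·SMe2 (2.5 mol%), 1-[2-(diphenylphosphino)ferrocenyl]ethyldicyclohexylphosphine (3 mol%, the enantiomer that attacks the Si face of C3 of 5), t-BuOMe, −75 °C; 1 M HCl
Reagents that add atoms: none
Why: Copper-catalysed asymmetric conjugate addition of a linear alkylmagnesium bromide to methyl crotonate (typically 90–95% ee for this pairing) sets C8 as R by Si-face delivery, and the isolated alkene is inert at −75 °C.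

**Step 3**
Reactants: 7 methyl (3R,7E)-3,7-dimethyl-9-phenylnon-7-enoate
Product: 9 [(4R,8E)-4,8-dimethyl-2-methylidene-10-phenyldec-8-en-1-yl]trimethylsilane, via bis-silyl carbinol 8 (not isolated)
Conditions: Me3SiCH2MgCl (4 equiv), CeCl3 (4 equiv), THF, −78 °C to rt; 1 M HCl; then SiO2, CH2Cl2, rt
Reagents that add atoms: (trimethylsilyl)methylmagnesium chloride, C[Si](C)(C)C[Mg]Cl
Why: Cerium-mediated double addition to the ester followed by Peterson elimination of one β-hydroxysilane arm (Bunnelle allylsilane synthesis) makes the ester carbon into C6 bearing C5 and the future C6 methyl carbon, and no stereocentre is touched.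

**Step 4**
Reactants: 9 [(4R,8E)-4,8-dimethyl-2-methylidene-10-phenyldec-8-en-1-yl]trimethylsilane
Product: 10 [(2E,7R)-9-(bromomethyl)-3,7-dimethyldeca-2,9-dien-1-yl]benzene
Conditions: NBS (1.0 equiv), CH2Cl2, −78 °C, dark
Reagents that add atoms: N-bromosuccinimide, O=C1CCC(=O)N1Br
Why: In this electrophilic bromodesilylation (SE2' reaction) the allylsilane is by far the most nucleophilic alkene, bromine enters at the methylidene terminus and loss of silicon regenerates the 1,1-disubstituted alkene.

**Step 5**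
Reactants: 11 (S)-lactic acid; 12 pivalaldehyde
Product: 13 (2S,5S)-2-tert-butyl-5-methyl-1,3-dioxolan-4-one
Conditions: p-TsOH (cat.), pentane, reflux, Dean–Stark; recrystallise from pentane/Et2O at −78 °C
Reagents that add atoms: none
Why: Acid-catalysed acetalisation (Seebach dioxolanone) favours the cis isomer, which is purified by cold crystallisation, so the lactate centre fixes the acetal centre as 2S.

**Step 6**
Reactants: 13 (2S,5S)-2-tert-butyl-5-methyl-1,3-dioxolan-4-one; 10 [(2E,7R)-9-(bromomethyl)-3,7-dimethyldeca-2,9-dien-1-yl]benzene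
Product: 15 (2S,5R)-2-tert-butyl-5-[(4R,8E)-4,8-dimethyl-2-methylidene-10-phenyldec-8-en-1-yl]-5-methyl-1,3-dioxolan-4-one, via lithium enolate 14 (not isolated)
Conditions: LiN(iPr)2 (1.05 equiv to 13), THF, −78 °C, 30 min; then 10 (0.8 equiv), −78 to −30 °C
Reagents that add atoms: none
Why: In this Seebach self-regeneration of stereocentres the planar enolate is allylated anti to the tert-butyl group (dr at least 95:5), which sets C4 as R with net retention; the few percent of (8S)-10 from step 2 become a diastereomer that is removed by chromatography.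

**Step 7**
Reactants: 15 (2S,5R)-2-tert-butyl-5-[(4R,8E)-4,8-dimethyl-2-methylidene-10-phenyldec-8-en-1-yl]-5-methyl-1,3-dioxolan-4-one
Product: 17 (5R)-5-[(4R,8E)-4,8-dimethyl-2-methylidene-10-phenyldec-8-en-1-yl]-4-hydroxy-5-methylfuran-2(5H)-one, via hydroxy keto ester 16 (not isolated)
Conditions: EtOAc (4 equiv), LiN(iPr)2 (4 equiv), THF, −78 °C; add 15, −78 to 0 °C; EtOH, 40 °C, 2 h; 1 M HCl
Reagents that add atoms: ethyl acetate, CCOC(C)=O
Why: In this crossed Claisen condensation on the activated dioxolanone carbonyl the acetal collapses with loss of pivalaldehyde and the freed tertiary alkoxide lactonises onto the ethyl ester, with the acidic tetronate as the sink; C4 is quaternary and cannot epimerise.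

**Step 8**
Reactants: 17 (5R)-5-[(4R,8E)-4,8-dimethyl-2-methylidene-10-phenyldec-8-en-1-yl]-4-hydroxy-5-methylfuran-2(5H)-one
Product: 20 (3R,4aR,7aR)-7a-hydroxy-3,4a-dimethyl-3-[(2R,6E)-2,6-dimethyl-8-phenyloct-6-en-1-yl]tetrahydrofuro[3,2-c][1,2]dioxin-6-one, via silyl peroxide 18 (not isolated), via hydroperoxide 19 (not isolated)
Conditions: trans-N,N'-bis(3,5-di-tert-butylsalicylidene)-1,2-cyclohexanediaminocobalt, Co(C36H52N2O2), divalent cobalt (10 mol%, the enantiomer that furnishes the 6R peroxide), N-methylimidazole (10 mol%), Et3SiH (3 equiv), t-BuOOH (2 mol%), O2/N2 5:95 (slow stream), ClCH2CH2Cl, −10 °C; then AcOH/THF/H2O, 0 °C to rt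
Reagents that add atoms: dioxygen, O=O
Why: Proposed new method: the cobalt hydride formed from the salen complex and Et3SiH transfers a hydrogen atom to the unhindered 1,1-disubstituted alkene much faster than to the trisubstituted C12=C13 alkene; because O2 is fed at about 0.05 bar to a cold solution containing an axial base, most dissolved O2 is held as the end-on superoxide of trivalent cobalt, so the tertiary C6 radical forms its C–O bond by radical–radical coupling with cobalt-bound oxygen inside the chiral salen cleft instead of with free O2; the acidic enol O–H of 17 hydrogen-bonds to that superoxide and gives a chair-like array resembling the product dioxane, with the β-branched chain equatorial and the new methyl axial, which is 6R (design goal dr at least 4:1, minor epimer removed by chromatography); silane then releases 18, mild acid frees 19, and 6-exo addition of its OOH to the C3 keto tautomer can only give the cis-fused bicycle with an axial anomeric OH, which is 3R; the closest known reaction type is the Mukaiyama–Isayama hydroperoxysilylation of alkenes (achiral cobalt diketonates, free O2, no control of the new centre) followed by peroxyhemiketalisation.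

**Compound list**
1 | 5-bromopent-1-yne | C#CCCCBr | starting material
2 | benzyl bromide | BrCc1ccccc1 | starting material
3 | [(1E)-5-bromo-2-methylpent-1-en-1-yl]dimethylaluminium | C/C(=C\[Al](C)C)CCCBr | intermediate (not isolated)
4 | [(2E)-6-bromo-3-methylhex-2-en-1-yl]benzene | C/C(=C\Cc1ccccc1)CCCBr | intermediate
5 | methyl (E)-but-2-enoate | C/C=C/C(=O)OC | starting material
6 | [(4E)-4-methyl-6-phenylhex-4-en-1-yl]magnesium bromide | C/C(=C\Cc1ccccc1)CCC[Mg]Br | intermediate (not isolated)
7 | methyl (3R,7E)-3,7-dimethyl-9-phenylnon-7-enoate | C/C(=C\Cc1ccccc1)CCC[C@@H](C)CC(=O)OC | intermediate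
8 | (4R,8E)-4,8-dimethyl-10-phenyl-1-(trimethylsilyl)-2-[(trimethylsilyl)methyl]dec-8-en-2-ol | C/C(=C\Cc1ccccc1)CCC[C@@H](C)CC(O)(C[Si](C)(C)C)C[Si](C)(C)C | intermediate (not isolated)
9 | [(4R,8E)-4,8-dimethyl-2-methylidene-10-phenyldec-8-en-1-yl]trimethylsilane | C/C(=C\Cc1ccccc1)CCC[C@@H](C)CC(=C)C[Si](C)(C)C | intermediate
10 | [(2E,7R)-9-(bromomethyl)-3,7-dimethyldeca-2,9-dien-1-yl]benzene | C/C(=C\Cc1ccccc1)CCC[C@@H](C)CC(=C)CBr | intermediate
11 | (S)-lactic acid | C[C@H](O)C(=O)O | starting material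
12 | pivalaldehyde | CC(C)(C)C=O | starting material
13 | (2S,5S)-2-tert-butyl-5-methyl-1,3-dioxolan-4-one | C[C@@H]1O[C@H](C(C)(C)C)OC1=O | intermediate
14 | lithium (2S)-2-tert-butyl-5-methyl-1,3-dioxol-4-olate | CC1=C([O-])O[C@@H](C(C)(C)C)O1.[Li+] | intermediate (not isolated)
15 | (2S,5R)-2-tert-butyl-5-[(4R,8E)-4,8-dimethyl-2-methylidene-10-phenyldec-8-en-1-yl]-5-methyl-1,3-dioxolan-4-one | C/C(=C\Cc1ccccc1)CCC[C@@H](C)CC(=C)C[C@@]1(C)O[C@H](C(C)(C)C)OC1=O | intermediate
16 | ethyl (4R,8R,12E)-4-hydroxy-4,8,12-trimethyl-6-methylidene-3-oxo-14-phenyltetradec-12-enoate | C/C(=C\Cc1ccccc1)CCC[C@@H](C)CC(=C)C[C@@](C)(O)C(=O)CC(=O)OCC | intermediate (not isolated)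
17 | (5R)-5-[(4R,8E)-4,8-dimethyl-2-methylidene-10-phenyldec-8-en-1-yl]-4-hydroxy-5-methylfuran-2(5H)-one | C/C(=C\Cc1ccccc1)CCC[C@@H](C)CC(=C)C[C@@]1(C)OC(=O)C=C1O | intermediate
18 | (5R)-4-hydroxy-5-methyl-5-[(2R,4R,8E)-2,4,8-trimethyl-10-phenyl-2-(triethylsilylperoxy)dec-8-en-1-yl]furan-2(5H)-one | C/C(=C\Cc1ccccc1)CCC[C@@H](C)C[C@@](C)(OO[Si](CC)(CC)CC)C[C@@]1(C)OC(=O)C=C1O | intermediate (not isolated)
19 | (5R)-5-[(2R,4R,8E)-2-hydroperoxy-2,4,8-trimethyl-10-phenyldec-8-en-1-yl]-4-hydroxy-5-methylfuran-2(5H)-one | C/C(=C\Cc1ccccc1)CCC[C@@H](C)C[C@@](C)(OO)C[C@@]1(C)OC(=O)C=C1O | intermediate (not isolated)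
20 | (3R,4aR,7aR)-7a-hydroxy-3,4a-dimethyl-3-[(2R,6E)-2,6-dimethyl-8-phenyloct-6-en-1-yl]tetrahydrofuro[3,2-c][1,2]dioxin-6-one (CNP0361739.2) | C/C(=C\Cc1ccccc1)CCC[C@@H](C)C[C@]1(C)C[C@@]2(C)OC(=O)C[C@@]2(O)OO1 | target

**Total steps:** 8.
**Longest linear sequence:** 7 (steps 1, 2, 3, 4, 6, 7, 8).

**Steps most likely to fail**

Step 8 (new method). The C6 radical may still be captured by free O2, which gives no control at C6. The acidic substrate may tie up the cobalt, and part of the peroxide may be over-reduced to the tertiary alcohol. The matched hand of the salen ligand also has to be found by running both enantiomers.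

The fallback gives up catalyst control and uses the established protect, peroxysilylate, deprotect and separate sequence.
- It sets out from 17, which is silylated (Et3SiCl, imidazole, CH2Cl2) to the neutral O-triethylsilyl tetronate F1.
- Standard hydroperoxysilylation follows, using bis(2,2,6,6-tetramethylheptane-3,5-dionato)cobalt, Co(C11H19O2)2, O2 (1 atm) and Et3SiH in ClCH2CH2Cl. It gives the (6R)-bis-silyl peroxide F2 and its (6S)-epimer F3 in about equal amounts.
- The mixture is desilylated with AcOH/THF/H2O. F2 comes back to the route at 19, which closes to 20.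
- F3 gives the (6S)-hydroperoxide F4 and from it the C6 epimer of the target F5. F5 is a diastereomer of 20 and is separated on silica or by HPLC.

Step 7. The carbonyl of 15 sits next to a quaternary carbon, the liberated pivalaldehyde consumes enolate, and the dianionic hydroxy keto ester may lactonise slowly.

The fallback sets out from 15 and builds the ring intramolecularly.
- K2CO3 in MeOH opens the acetal to the α-hydroxy methyl ester F6.
- Ac2O, Et3N and DMAP give its acetate F7.
- LiN(SiMe3)2 (2.5 equiv, THF, −78 °C to rt) effects a Dieckmann cyclisation that comes back to the route at 17.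

Step 4. Electrophilic bromine may also attack the C12=C13 alkene or over-brominate.

The fallback avoids any electrophilic halogen. It sets out from 7, so it replaces steps 3 and 4.
- Kulinkovich cyclopropanation (EtMgBr, Ti(OiPr)4, Et2O) gives the cyclopropanol F8.
- MsCl and Et3N give its mesylate F9.
- MgBr2·OEt2 in refluxing Et2O opens the cyclopropyl cation to the 2-substituted allyl bromide, which comes back to the route at 10.

**Further compounds**
F1 | step 8 | (5R)-5-[(4R,8E)-4,8-dimethyl-2-methylidene-10-phenyldec-8-en-1-yl]-5-methyl-4-(triethylsilyloxy)furan-2(5H)-one | C/C(=C\Cc1ccccc1)CCC[C@@H](C)CC(=C)C[C@@]1(C)OC(=O)C=C1O[Si](CC)(CC)CC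
F2 | step 8 | (5R)-5-methyl-4-(triethylsilyloxy)-5-[(2R,4R,8E)-2,4,8-trimethyl-10-phenyl-2-(triethylsilylperoxy)dec-8-en-1-yl]furan-2(5H)-one | C/C(=C\Cc1ccccc1)CCC[C@@H](C)C[C@@](C)(OO[Si](CC)(CC)CC)C[C@@]1(C)OC(=O)C=C1O[Si](CC)(CC)CC
F3 | step 8 | (5R)-5-methyl-4-(triethylsilyloxy)-5-[(2S,4R,8E)-2,4,8-trimethyl-10-phenyl-2-(triethylsilylperoxy)dec-8-en-1-yl]furan-2(5H)-one | C/C(=C\Cc1ccccc1)CCC[C@@H](C)C[C@](C)(OO[Si](CC)(CC)CC)C[C@@]1(C)OC(=O)C=C1O[Si](CC)(CC)CC
F4 | step 8 | (5R)-5-[(2S,4R,8E)-2-hydroperoxy-2,4,8-trimethyl-10-phenyldec-8-en-1-yl]-4-hydroxy-5-methylfuran-2(5H)-one | C/C(=C\Cc1ccccc1)CCC[C@@H](C)C[C@](C)(OO)C[C@@]1(C)OC(=O)C=C1O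
F5 | step 8 | (3S,4aR,7aR)-7a-hydroxy-3,4a-dimethyl-3-[(2R,6E)-2,6-dimethyl-8-phenyloct-6-en-1-yl]tetrahydrofuro[3,2-c][1,2]dioxin-6-one | C/C(=C\Cc1ccccc1)CCC[C@@H](C)C[C@@]1(C)C[C@@]2(C)OC(=O)C[C@@]2(O)OO1
F6 | step 7 | methyl (2R,6R,10E)-2-hydroxy-2,6,10-trimethyl-4-methylidene-12-phenyldodec-10-enoate | C/C(=C\Cc1ccccc1)CCC[C@@H](C)CC(=C)C[C@@](C)(O)C(=O)OC
F7 | step 7 | methyl (2R,6R,10E)-2-acetoxy-2,6,10-trimethyl-4-methylidene-12-phenyldodec-10-enoate | C/C(=C\Cc1ccccc1)CCC[C@@H](C)CC(=C)C[C@@](C)(OC(C)=O)C(=O)OC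
F8 | step 4 | 1-[(2R,6E)-2,6-dimethyl-8-phenyloct-6-en-1-yl]cyclopropan-1-ol | C/C(=C\Cc1ccccc1)CCC[C@@H](C)CC1(O)CC1
F9 | step 4 | 1-[(2R,6E)-2,6-dimethyl-8-phenyloct-6-en-1-yl]cyclopropyl methanesulfonate | C/C(=C\Cc1ccccc1)CCC[C@@H](C)CC1(OS(C)(=O)=O)CC1
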